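**Retrosynthetic overview**

1. The route rests on the neighbouring C6 carboxyl and C7 methyl groups of the hexasubstituted benzene ring of the chroman, which sit between the C5 oxygen and the C8 prenyl group (chroman numbering).
2. After removal of the C5 MOM ether, the C7–CH3 and C6–CO2H bonds are both cut back to a 6,7-aryne, released from the 6-iodo-7-(4-chlorobenzenesulfonate) 21 and taken up by MeMgCl and CO2.
3. 21 goes back to the 2-dienylchroman 17 by lithiation–iodination at the only aromatic C–H (C6) and an SEM-to-sulfonate exchange at O7; the diene comes from a Heck coupling on the 2-vinylchroman 15.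
4. The benzene ring is present from the start and the dihydropyran ring is the only ring made: it is closed at O1–C2 by palladium-catalysed asymmetric allylic etherification of phenol carbonate 14, which also sets C2.
5. 14 comes from 2,4,6-trihydroxybenzaldehyde: hydrogen bonding to the formyl group differentiates the three oxygens, a Claisen rearrangement places the prenyl group, and a B-alkyl Suzuki coupling with (Z)-3-iodobut-2-en-1-ol builds the side chain.

Key step: step 15

Abbreviations: MOM = methoxymethyl; SEM = 2-(trimethylsilyl)ethoxymethyl; prenyl = 3-methylbut-2-en-1-yl; dienyl = (1E)-4-methylpenta-1,3-dien-1-yl; chroman = 3,4-dihydro-2H-chromene; (S,S)-L = N,N'-[(1S,2S)-cyclohexane-1,2-diyl]bis[2-(diphenylphosphanyl)benzamide].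

Assumption: the (S,S) antipode of the ligand in step 10 is taken to deliver the 2R chroman from the Z carbonate; if the first run shows the opposite sense, the (R,R) ligand is used and nothing else changes.

**Route**

Step 1
Reactants: 1 2,4,6-trihydroxybenzaldehyde
Product: 2 2,6-dihydroxy-4-(SEM-oxy)benzaldehyde
Conditions: SEMCl (1.0 equiv), iPr2NEt, CH2Cl2/THF, −20 → 0 °C
Reagents that add atoms: 2-(trimethylsilyl)ethoxymethyl chloride, C[Si](C)(C)CCOCCl
Why: O-alkylation with an α-chloro ether should take the 4-hydroxyl selectively, because it is the only one not held in a hydrogen bond to the formyl group.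

Step 2
Reactants: 2 2,6-dihydroxy-4-(SEM-oxy)benzaldehyde
Product: 3 2-hydroxy-6-(MOM-oxy)-4-(SEM-oxy)benzaldehyde
Conditions: MOMCl (1.1 equiv), iPr2NEt, CH2Cl2, 0 °C → rt
Reagents that add atoms: chloromethyl methyl ether, COCCl
Why: MOM ether formation at one of the two equivalent ortho hydroxyls should stop at mono-protection, because the remaining hydroxyl is then bound more firmly to the aldehyde oxygen.

Step 3
Reactants: 4 2-methylbut-3-en-2-ol
Product: 5 methyl 2-methylbut-3-en-2-yl carbonate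
Conditions: n-BuLi, THF, −78 °C; ClCO2Me, −78 → 0 °C
Reagents that add atoms: methyl chloroformate, COC(=O)Cl
Why: Acylation of the lithium alkoxide of a tertiary alcohol with a chloroformate is a standard carbonate synthesis.

Step 4
Reactants: 3 2-hydroxy-6-(MOM-oxy)-4-(SEM-oxy)benzaldehyde; 5 methyl 2-methylbut-3-en-2-yl carbonate
Product: 6 2-(MOM-oxy)-6-[(2-methylbut-3-en-2-yl)oxy]-4-(SEM-oxy)benzaldehyde
Conditions: Pd(PPh3)4 (3 mol %), THF, 0 °C → rt
Reagents that add atoms: none
Why: In this Tsuji–Trost allylic etherification the phenoxide should attack the more substituted terminus of the 1,1-dimethylallyl palladium complex under kinetic control and give the tertiary aryl ether.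

Step 5
Reactants: 6 2-(MOM-oxy)-6-[(2-methylbut-3-en-2-yl)oxy]-4-(SEM-oxy)benzaldehyde
Product: 7 2-hydroxy-6-(MOM-oxy)-3-prenyl-4-(SEM-oxy)benzaldehyde
Conditions: toluene, 110 °C (sealed tube)
Reagents that add atoms: none
Why: The aromatic Claisen rearrangement ([3,3] shift) can deliver the allyl terminus only to the one free ortho carbon, since the other bears the formyl group, and the allyl unit inverts to the linear prenyl group.

Step 6
Reactants: 7 2-hydroxy-6-(MOM-oxy)-3-prenyl-4-(SEM-oxy)benzaldehyde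
Product: 8 2-ethenyl-3-(MOM-oxy)-6-prenyl-5-(SEM-oxy)phenol
Conditions: MePPh3Br (2.6 equiv), KOtBu (2.5 equiv), THF, 0 °C → rt
Reagents that add atoms: methyltriphenylphosphonium bromide, C[P+](c1ccccc1)(c1ccccc1)c1ccccc1.[Br-]
Why: Wittig methylenation with excess ylide should first deprotonate the phenol and then convert the aldehyde into the styrene.

Step 7
Reactants: 9 but-2-yn-1-ol
Product: 11 (2Z)-3-iodobut-2-en-1-ol, via cyclic alkenylalanate 10 (not isolated)
Conditions: NaAlH2(OCH2CH2OMe)2, THF, 0 °C → rt; I2, THF, −78 °C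
Reagents that add atoms: iodine, II
Why: Hydroxyl-directed trans-hydroalumination places aluminium on C3 in a five-membered alanate, and iodinolysis of the C–Al bond with retention should give the Z iodide.

Step 8
Reactants: 8 2-ethenyl-3-(MOM-oxy)-6-prenyl-5-(SEM-oxy)phenol; 11 (2Z)-3-iodobut-2-en-1-ol
Product: 13 (2Z)-5-[2-hydroxy-6-(MOM-oxy)-3-prenyl-4-(SEM-oxy)phenyl]-3-methylpent-2-en-1-ol, via bis(9-BBN) adduct 12 (not isolated)
Conditions: 9-BBN-H (2.5 equiv), THF, 0 → 40 °C; then 3 M aq. NaOH, 11, PdCl2(dppf) (5 mol %), THF/DMF, rt → 45 °C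
Reagents that add atoms: none
Why: Anti-Markovnikov hydroboration by 9-BBN-H should pick the styrene over the trisubstituted prenyl alkene, and the B-alkyl Suzuki–Miyaura coupling retains the geometry of the alkenyl iodide, so the trisubstituted alkene is formed as the Z isomer.

Step 9
Reactants: 13 (2Z)-5-[2-hydroxy-6-(MOM-oxy)-3-prenyl-4-(SEM-oxy)phenyl]-3-methylpent-2-en-1-ol
Product: 14 (2Z)-5-[2-hydroxy-6-(MOM-oxy)-3-prenyl-4-(SEM-oxy)phenyl]-3-methylpent-2-en-1-yl methyl carbonate
Conditions: ClCO2Me (1.1 equiv), pyridine, CH2Cl2, −20 °C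
Reagents that add atoms: methyl chloroformate, COC(=O)Cl
Why: Acylation should occur at the primary allylic alcohol, because the phenol is flanked by two ortho carbon substituents and reacts far more slowly under pyridine.

Step 10
Reactants: 14 (2Z)-5-[2-hydroxy-6-(MOM-oxy)-3-prenyl-4-(SEM-oxy)phenyl]-3-methylpent-2-en-1-yl methyl carbonate
Product: 15 (2R)-2-ethenyl-5-(MOM-oxy)-2-methyl-8-prenyl-7-(SEM-oxy)chroman
Conditions: Pd2(dba)3·CHCl3 (2.5 mol %), (S,S)-L (7.5 mol %), AcOH (1 equiv), CH2Cl2, rt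
Reagents that add atoms: none
Why: In this palladium-catalysed asymmetric allylic etherification (Tsuji–Trost type) the tethered phenol attacks the tertiary terminus of the π-allylpalladium complex in a 6-exo sense, and the chiral pocket of the (S,S) ligand selects the face of attack among the interconverting diastereomeric complexes, which is expected to set C2 as R.

Step 11
Reactants: 15 (2R)-2-ethenyl-5-(MOM-oxy)-2-methyl-8-prenyl-7-(SEM-oxy)chroman; 16 1-bromo-2-methylprop-1-ene
Product: 17 (2R)-2-dienyl-5-(MOM-oxy)-2-methyl-8-prenyl-7-(SEM-oxy)chroman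
Conditions: Pd(OAc)2 (5 mol %), Bu4NCl, K2CO3, DMF, 60 °C (sealed tube)
Reagents that add atoms: none
Why: In this Heck alkenylation the isobutenyl group should add to the terminal vinyl carbon, and because the quaternary C2 carries no hydrogen, β-hydride elimination can only give the conjugated E diene without touching the stereocenter.

Step 12
Reactants: 17 (2R)-2-dienyl-5-(MOM-oxy)-2-methyl-8-prenyl-7-(SEM-oxy)chroman
Product: 19 (2R)-2-dienyl-6-iodo-5-(MOM-oxy)-2-methyl-8-prenyl-7-(SEM-oxy)chroman, via C6 aryllithium 18 (not isolated)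
Conditions: n-BuLi, TMEDA, THF, −78 → −40 °C; I2 (1.1 equiv), THF, −78 °C; aq. Na2S2O3
Reagents that add atoms: iodine, II
Why: Directed ortho-metalation should occur at C6, the only aromatic C–H, which lies between two acetal oxygens that chelate lithium, and the aryllithium is iodinated faster than iodine can attack the alkenes.

Step 13
Reactants: 19 (2R)-2-dienyl-6-iodo-5-(MOM-oxy)-2-methyl-8-prenyl-7-(SEM-oxy)chroman
Product: 20 (2R)-2-dienyl-6-iodo-5-(MOM-oxy)-2-methyl-8-prenylchroman-7-ol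
Conditions: Bu4NF, THF/DMPU, 60 °C; aq. NH4Cl
Reagents that add atoms: none
Why: Fluoride attacks silicon and the SEM ether fragments to ethene, formaldehyde and the phenoxide, while the MOM ether, the iodide and the alkenes are inert to these basic conditions.

Step 14
Reactants: 20 (2R)-2-dienyl-6-iodo-5-(MOM-oxy)-2-methyl-8-prenylchroman-7-ol
Product: 21 (2R)-2-dienyl-6-iodo-5-(MOM-oxy)-2-methyl-8-prenylchroman-7-yl 4-chlorobenzenesulfonate
Conditions: 4-ClC6H4SO2Cl, Et3N, DMAP (cat.), CH2Cl2, 0 °C → rt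
Reagents that add atoms: 4-chlorobenzenesulfonyl chloride, O=S(=O)(Cl)c1ccc(Cl)cc1
Why: DMAP-catalysed sulfonylation of a phenol is reliable even when the hydroxyl is flanked by two ortho substituents.

Step 15
Reactants: 21 (2R)-2-dienyl-6-iodo-5-(MOM-oxy)-2-methyl-8-prenylchroman-7-yl 4-chlorobenzenesulfonate; 22 methylmagnesium chloride; 23 carbon dioxide
Product: 27 (2R)-2-dienyl-5-(MOM-oxy)-2,7-dimethyl-8-prenylchroman-6-carboxylic acid, via C6 arylmagnesium sulfonate 24 (not isolated), via 6,7-aryne 25 (not isolated), via 7-methyl C6 arylmagnesium 26 (not isolated)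
Conditions: iPrMgCl·LiCl (1.1 equiv), THF, −78 °C; MeMgCl (5 equiv), −78 → 25 °C; CO2 (g), −20 → 0 °C; aq. NaH2PO4
Reagents that add atoms: none
Why: Iodine–magnesium exchange at C6 gives arylmagnesium 24, which is stable at −78 °C and on warming expels the C7 4-chlorobenzenesulfonate to release the 6,7-aryne 25; MeMgCl adds across the strained triple bond and the resulting arylmagnesium 26 is carboxylated by CO2, so the C7–CH3 and C6–CO2H bonds form in one flask. The closest known reaction type is the generation of arynes from 2-magnesiated aryl arenesulfonates, followed by addition of a magnesium nucleophile to a 3-alkoxyaryne and trapping of the adduct with an electrophile. No ring is closed and no stereocenter is formed; C2 is remote and the conditions are basic throughout. The step needs regioselectivity for methyl attack at C7, and this is secured by the inductively withdrawing C5 MOM-oxy group, which distorts the aryne so that C7 is the more electrophilic terminus and leaves the carbanion at C6 beside the oxygen, where it is stabilised and chelated by the acetal; this electronic bias must outweigh the steric effect of the C8 prenyl group next to C7. It also needs chemoselectivity: complete exchange before MeMgCl is added prevents isopropyl transfer, and the large excess of MeMgCl present while the aryne forms should outrun an intramolecular ene or [2+2] reaction with the prenyl group and capture by 24 or by the diene.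

Step 16
Reactants: 27 (2R)-2-dienyl-5-(MOM-oxy)-2,7-dimethyl-8-prenylchroman-6-carboxylic acid
Product: 28 (2R)-5-hydroxy-2,7-dimethyl-2-[(1E)-4-methylpenta-1,3-dien-1-yl]-8-(3-methylbut-2-en-1-yl)chroman-6-carboxylic acid
Conditions: Me3SiOTf (3 equiv), 2,2'-bipyridyl (4.5 equiv), CH2Cl2, 0 °C; then H2O, rt
Reagents that add atoms: none
Why: The silyl triflate–bipyridyl pair converts an aryl MOM ether into the aryl silyl ether through a bipyridinium acetal, which water hydrolyses, so the cleavage runs without free acid and the tertiary dienylic C2–O bond should not ionise.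

**Compound list**

1 | 2,4,6-trihydroxybenzaldehyde | O=Cc1c(O)cc(O)cc1O | starting material
2 | 2,6-dihydroxy-4-{[2-(trimethylsilyl)ethoxy]methoxy}benzaldehyde | O=Cc1c(O)cc(OCOCC[Si](C)(C)C)cc1O | intermediate
3 | 2-hydroxy-6-(methoxymethoxy)-4-{[2-(trimethylsilyl)ethoxy]methoxy}benzaldehyde | O=Cc1c(O)cc(OCOCC[Si](C)(C)C)cc1OCOC | intermediate
4 | 2-methylbut-3-en-2-ol | CC(C)(O)C=C | starting material
5 | methyl 2-methylbut-3-en-2-yl carbonate | COC(=O)OC(C)(C)C=C | intermediate
6 | 2-(methoxymethoxy)-6-[(2-methylbut-3-en-2-yl)oxy]-4-{[2-(trimethylsilyl)ethoxy]methoxy}benzaldehyde | O=Cc1c(OC(C)(C)C=C)cc(OCOCC[Si](C)(C)C)cc1OCOC | intermediate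
7 | 2-hydroxy-6-(methoxymethoxy)-3-(3-methylbut-2-en-1-yl)-4-{[2-(trimethylsilyl)ethoxy]methoxy}benzaldehyde | O=Cc1c(O)c(CC=C(C)C)c(OCOCC[Si](C)(C)C)cc1OCOC | intermediate
8 | 2-ethenyl-3-(methoxymethoxy)-6-(3-methylbut-2-en-1-yl)-5-{[2-(trimethylsilyl)ethoxy]methoxy}phenol | C=Cc1c(O)c(CC=C(C)C)c(OCOCC[Si](C)(C)C)cc1OCOC | intermediate
9 | but-2-yn-1-ol | CC#CCO | starting material
10 | sodium 2,2-bis(2-methoxyethoxy)-3-methyl-2,5-dihydro-1,2-oxaluminol-2-uide (cyclic alkenylalanate) | CC1=CCO[Al-]1(OCCOC)OCCOC.[Na+] | intermediate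
11 | (2Z)-3-iodobut-2-en-1-ol | OC/C=C(/C)I | intermediate
12 | 9-{2-[2-(9-borabicyclo[3.3.1]nonan-9-yloxy)-6-(methoxymethoxy)-3-(3-methylbut-2-en-1-yl)-4-{[2-(trimethylsilyl)ethoxy]methoxy}phenyl]ethyl}-9-borabicyclo[3.3.1]nonane | COCOc1cc(OCOCC[Si](C)(C)C)c(CC=C(C)C)c(OB2C3CCCC2CCC3)c1CCB1C2CCCC1CCC2 | intermediate
13 | (2Z)-5-[2-hydroxy-6-(methoxymethoxy)-3-(3-methylbut-2-en-1-yl)-4-{[2-(trimethylsilyl)ethoxy]methoxy}phenyl]-3-methylpent-2-en-1-ol | OC/C=C(/C)CCc1c(O)c(CC=C(C)C)c(OCOCC[Si](C)(C)C)cc1OCOC | intermediate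
14 | (2Z)-5-[2-hydroxy-6-(methoxymethoxy)-3-(3-methylbut-2-en-1-yl)-4-{[2-(trimethylsilyl)ethoxy]methoxy}phenyl]-3-methylpent-2-en-1-yl methyl carbonate | COC(=O)OC/C=C(/C)CCc1c(O)c(CC=C(C)C)c(OCOCC[Si](C)(C)C)cc1OCOC | intermediate
15 | (2R)-2-ethenyl-5-(methoxymethoxy)-2-methyl-8-(3-methylbut-2-en-1-yl)-7-{[2-(trimethylsilyl)ethoxy]methoxy}chroman | C=C[C@@]1(C)CCc2c(OCOC)cc(OCOCC[Si](C)(C)C)c(CC=C(C)C)c2O1 | intermediate
16 | 1-bromo-2-methylprop-1-ene | CC(C)=CBr | starting material
17 | (2R)-5-(methoxymethoxy)-2-methyl-2-[(1E)-4-methylpenta-1,3-dien-1-yl]-8-(3-methylbut-2-en-1-yl)-7-{[2-(trimethylsilyl)ethoxy]methoxy}chroman | CC(C)=C/C=C/[C@@]1(C)CCc2c(OCOC)cc(OCOCC[Si](C)(C)C)c(CC=C(C)C)c2O1 | intermediate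
18 | [(2R)-5-(methoxymethoxy)-2-methyl-2-[(1E)-4-methylpenta-1,3-dien-1-yl]-8-(3-methylbut-2-en-1-yl)-7-{[2-(trimethylsilyl)ethoxy]methoxy}chroman-6-yl]lithium | CC(C)=C/C=C/[C@@]1(C)CCc2c(OCOC)c([Li])c(OCOCC[Si](C)(C)C)c(CC=C(C)C)c2O1 | intermediate
19 | (2R)-6-iodo-5-(methoxymethoxy)-2-methyl-2-[(1E)-4-methylpenta-1,3-dien-1-yl]-8-(3-methylbut-2-en-1-yl)-7-{[2-(trimethylsilyl)ethoxy]methoxy}chroman | CC(C)=C/C=C/[C@@]1(C)CCc2c(OCOC)c(I)c(OCOCC[Si](C)(C)C)c(CC=C(C)C)c2O1 | intermediate
20 | (2R)-6-iodo-5-(methoxymethoxy)-2-methyl-2-[(1E)-4-methylpenta-1,3-dien-1-yl]-8-(3-methylbut-2-en-1-yl)chroman-7-ol | CC(C)=C/C=C/[C@@]1(C)CCc2c(OCOC)c(I)c(O)c(CC=C(C)C)c2O1 | intermediate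
21 | (2R)-6-iodo-5-(methoxymethoxy)-2-methyl-2-[(1E)-4-methylpenta-1,3-dien-1-yl]-8-(3-methylbut-2-en-1-yl)chroman-7-yl 4-chlorobenzenesulfonate | CC(C)=C/C=C/[C@@]1(C)CCc2c(OCOC)c(I)c(OS(=O)(=O)c3ccc(Cl)cc3)c(CC=C(C)C)c2O1 | intermediate
22 | methylmagnesium chloride | C[Mg]Cl | starting material
23 | carbon dioxide | O=C=O | starting material
24 | chloro[(2R)-7-(4-chlorobenzenesulfonyloxy)-5-(methoxymethoxy)-2-methyl-2-[(1E)-4-methylpenta-1,3-dien-1-yl]-8-(3-methylbut-2-en-1-yl)chroman-6-yl]magnesium | CC(C)=C/C=C/[C@@]1(C)CCc2c(OCOC)c([Mg]Cl)c(OS(=O)(=O)c3ccc(Cl)cc3)c(CC=C(C)C)c2O1 | intermediate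
25 | (2R)-6,7-didehydro-5-(methoxymethoxy)-2-methyl-2-[(1E)-4-methylpenta-1,3-dien-1-yl]-8-(3-methylbut-2-en-1-yl)chroman (6,7-aryne) | CC(C)=C/C=C/[C@@]1(C)CCC2=C(OCOC)C#CC(CC=C(C)C)=C2O1 | intermediate
26 | chloro[(2R)-5-(methoxymethoxy)-2,7-dimethyl-2-[(1E)-4-methylpenta-1,3-dien-1-yl]-8-(3-methylbut-2-en-1-yl)chroman-6-yl]magnesium | CC(C)=C/C=C/[C@@]1(C)CCc2c(OCOC)c([Mg]Cl)c(C)c(CC=C(C)C)c2O1 | intermediate
27 | (2R)-5-(methoxymethoxy)-2,7-dimethyl-2-[(1E)-4-methylpenta-1,3-dien-1-yl]-8-(3-methylbut-2-en-1-yl)chroman-6-carboxylic acid | CC(C)=C/C=C/[C@@]1(C)CCc2c(OCOC)c(C(=O)O)c(C)c(CC=C(C)C)c2O1 | intermediate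
28 | (2R)-5-hydroxy-2,7-dimethyl-2-[(1E)-4-methylpenta-1,3-dien-1-yl]-8-(3-methylbut-2-en-1-yl)chroman-6-carboxylic acid | CC(C)=C/C=C/[C@@]1(C)CCc2c(O)c(C(=O)O)c(C)c(CC=C(C)C)c2O1 | target

**Step count and risks**

Total step count: 16. Longest linear sequence: 14 steps (steps 1, 2, 4, 5, 6, 8, 9, 10, 11, 12, 13, 14, 15, 16); steps 3 and 7 make the two side reagents.

Steps most likely to fail:

Step 15. The aryne may be consumed by the neighbouring C8 prenyl group (intramolecular ene or [2+2] reaction) or by unreacted arylmagnesium before MeMgCl adds, or methyl may add at C6 if the steric bias of the prenyl group overrides the C5 oxygen. The fallback sets out from diene 17 and avoids the aryne. The same C6 aryllithium 18 is quenched with methyl chloroformate to give methyl (2R)-2-dienyl-5-(MOM-oxy)-2-methyl-8-prenyl-7-(SEM-oxy)chroman-6-carboxylate F1. Bu4NF in THF/DMPU removes the SEM group and gives the 7-hydroxy ester F2. PhNTf2 and K2CO3 in DMF convert it into the 7-triflate F3. Negishi coupling with MeZnCl (Pd(OAc)2, SPhos, THF, 40 °C) puts the methyl group on C7 and gives the 7-methyl methyl ester F4. SN2 demethylation of the hindered ester with NaSCH2CH2CH3 in DMF then gives acid 27, where the route is rejoined before step 16.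

Step 11. The alkylpalladium intermediate may lose the aryloxide by β-elimination, or zerovalent palladium may ionise the tertiary allylic aryl ether; either process opens the pyran ring or erodes the configuration at C2. The fallback sets out from Z-allylic alcohol 13 and makes steps 9 to 11 unnecessary. Sharpless asymmetric epoxidation (Ti(OiPr)4, D-(−)-diethyl tartrate, tBuOOH, 4 Å sieves, CH2Cl2, −20 °C) should give the (2R,3S)-epoxy alcohol F5. With catalytic camphorsulfonic acid in CH2Cl2 at 0 °C the phenol opens the epoxide at the tertiary carbon with inversion in a 6-exo sense and gives the (2R)-chroman diol F6. NaIO4 in THF/H2O cleaves the diol to the (2R)-chroman-2-carbaldehyde F7. Horner–Wadsworth–Emmons olefination with the lithium anion of diethyl (3-methylbut-2-en-1-yl)phosphonate (THF, −78 °C → rt) then gives E diene 17, where the route is rejoined before step 12.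

Step 8. The electron-rich free 2-vinylphenol may oligomerise before or during hydroboration, and the phenol consumes borane, so hydroboration may stay incomplete. The fallback sets out from aldehyde 7 and masks the phenol. tBuMe2SiOTf and 2,6-lutidine give the tert-butyldimethylsilyl ether F8, and Wittig methylenation gives the silyl-protected styrene F9. Hydroboration with 9-BBN-H gives the B-alkyl-9-BBN adduct F10, which is coupled in the same flask with 11 (PdCl2(dppf), aq. NaOH) to give the silyl-protected Z-allylic alcohol F11. Bu4NF at 0 °C removes the aryl silyl group without touching the SEM ether and gives 13, where the route is rejoined before step 9.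

Further compounds
F1 | step 15 | methyl (2R)-5-(methoxymethoxy)-2-methyl-2-[(1E)-4-methylpenta-1,3-dien-1-yl]-8-(3-methylbut-2-en-1-yl)-7-{[2-(trimethylsilyl)ethoxy]methoxy}chroman-6-carboxylate | CC(C)=C/C=C/[C@@]1(C)CCc2c(OCOC)c(C(=O)OC)c(OCOCC[Si](C)(C)C)c(CC=C(C)C)c2O1
F2 | step 15 | methyl (2R)-7-hydroxy-5-(methoxymethoxy)-2-methyl-2-[(1E)-4-methylpenta-1,3-dien-1-yl]-8-(3-methylbut-2-en-1-yl)chroman-6-carboxylate | CC(C)=C/C=C/[C@@]1(C)CCc2c(OCOC)c(C(=O)OC)c(O)c(CC=C(C)C)c2O1
F3 | step 15 | methyl (2R)-5-(methoxymethoxy)-2-methyl-2-[(1E)-4-methylpenta-1,3-dien-1-yl]-8-(3-methylbut-2-en-1-yl)-7-(trifluoromethanesulfonyloxy)chroman-6-carboxylate | CC(C)=C/C=C/[C@@]1(C)CCc2c(OCOC)c(C(=O)OC)c(OS(=O)(=O)C(F)(F)F)c(CC=C(C)C)c2O1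
F4 | step 15 | methyl (2R)-5-(methoxymethoxy)-2,7-dimethyl-2-[(1E)-4-methylpenta-1,3-dien-1-yl]-8-(3-methylbut-2-en-1-yl)chroman-6-carboxylate | CC(C)=C/C=C/[C@@]1(C)CCc2c(OCOC)c(C(=O)OC)c(C)c(CC=C(C)C)c2O1
F5 | step 11 | [(2R,3S)-3-{2-[2-hydroxy-6-(methoxymethoxy)-3-(3-methylbut-2-en-1-yl)-4-{[2-(trimethylsilyl)ethoxy]methoxy}phenyl]ethyl}-3-methyloxiran-2-yl]methanol | OC[C@H]1O[C@@]1(C)CCc1c(O)c(CC=C(C)C)c(OCOCC[Si](C)(C)C)cc1OCOC
F6 | step 11 | (1R)-1-[(2R)-5-(methoxymethoxy)-2-methyl-8-(3-methylbut-2-en-1-yl)-7-{[2-(trimethylsilyl)ethoxy]methoxy}chroman-2-yl]ethane-1,2-diol | OC[C@@H](O)[C@@]1(C)CCc2c(OCOC)cc(OCOCC[Si](C)(C)C)c(CC=C(C)C)c2O1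
F7 | step 11 | (2R)-5-(methoxymethoxy)-2-methyl-8-(3-methylbut-2-en-1-yl)-7-{[2-(trimethylsilyl)ethoxy]methoxy}chroman-2-carbaldehyde | O=C[C@@]1(C)CCc2c(OCOC)cc(OCOCC[Si](C)(C)C)c(CC=C(C)C)c2O1
F8 | step 8 | 2-[(tert-butyldimethylsilyl)oxy]-6-(methoxymethoxy)-3-(3-methylbut-2-en-1-yl)-4-{[2-(trimethylsilyl)ethoxy]methoxy}benzaldehyde | O=Cc1c(O[Si](C)(C)C(C)(C)C)c(CC=C(C)C)c(OCOCC[Si](C)(C)C)cc1OCOC
F9 | step 8 | tert-butyl[2-ethenyl-3-(methoxymethoxy)-6-(3-methylbut-2-en-1-yl)-5-{[2-(trimethylsilyl)ethoxy]methoxy}phenoxy]dimethylsilane | C=Cc1c(O[Si](C)(C)C(C)(C)C)c(CC=C(C)C)c(OCOCC[Si](C)(C)C)cc1OCOC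
F10 | step 8 | 9-{2-[2-[(tert-butyldimethylsilyl)oxy]-6-(methoxymethoxy)-3-(3-methylbut-2-en-1-yl)-4-{[2-(trimethylsilyl)ethoxy]methoxy}phenyl]ethyl}-9-borabicyclo[3.3.1]nonane | CC(C)=CCc1c(O[Si](C)(C)C(C)(C)C)c(CCB2C3CCCC2CCC3)c(OCOC)cc1OCOCC[Si](C)(C)C
F11 | step 8 | (2Z)-5-[2-[(tert-butyldimethylsilyl)oxy]-6-(methoxymethoxy)-3-(3-methylbut-2-en-1-yl)-4-{[2-(trimethylsilyl)ethoxy]methoxy}phenyl]-3-methylpent-2-en-1-ol | OC/C=C(/C)CCc1c(O[Si](C)(C)C(C)(C)C)c(CC=C(C)C)c(OCOCC[Si](C)(C)C)cc1OCOC
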